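**Strategy.** The route rests on disconnecting the C8–C9 bond of the seven-membered ring. The ring segment C6–C7(=CH2)–C8 is the same oxygenated isoprene unit as the C14 side-chain terminus, so C8 can be the terminal carbon of an isopropenyl carbinol that reaches an aldehyde carbon C9 held on C10 of the five-membered ring. A Lewis-acid-promoted intramolecular carbonyl-ene reaction then forms C8–C9, closes the hydroazulene and turns the C7 methyl into the exocyclic methylene in one operation. The precursor is a fully substituted cyclopentane (C1, C4, C10 set) bearing the C10 aldehyde, a silylated isopropenyl carbinol arm on quaternary C4 and the silylated side chain on C1.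

Key step: step 18

Numbering used for all compounds: five-membered ring C1 (CH bearing the side chain), C2, C3, C4 (quaternary, methyl), C10 (ring-fusion CH); seven-membered ring C4, C5, C6 (acetoxy), C7 (exocyclic methylene), C8, C9, C10; side chain C11 (tertiary carbinol), C12, C13, C14 (acetoxy), C15 (isopropenyl carbon). On the cyclopentane, C11 (on C1), C9 (on C10) and the C4 methyl lie on one face and C5 on the other.

Remark on the chemistry: the target is taken as the enantiomer drawn, (1S,4R,6S,10S,11S,14S) in this numbering. The C9 carbinol formed in step 18 is left unassigned because step 20 removes it.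

**Step 1**
Reactants: 1 geraniol
Product: 2 (2S,3S)-2,3-epoxygeraniol
Conditions: Ti(OiPr)4 (cat.), L-(+)-diethyl tartrate (cat.), t-BuOOH, 4 Å molecular sieves, CH2Cl2, −20 °C
Reagents that add atoms: tert-butyl hydroperoxide, CC(C)(C)OO
Why: Sharpless asymmetric epoxidation: the allylic hydroxyl binds the titanium tartrate peroxide complex, so only the allylic alkene reacts and L-(+)-tartrate should deliver oxygen to the face that gives the (2S,3S)-epoxide, which fixes C11 and, after the later inversion, C1.

**Step 2**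
Reactants: 2 (2S,3S)-2,3-epoxygeraniol
Product: 3 tert-butyldimethylsilyl ether of 2
Conditions: t-BuMe2SiCl, imidazole, CH2Cl2, 0 °C → rt
Reagents that add atoms: tert-butyldimethylsilyl chloride, CC(C)(C)[Si](C)(C)Cl
Why: Standard silylation of a primary alcohol, which removes the alkoxide that could start a Payne rearrangement under the basic conditions of the next step.

**Step 3**
Reactants: 3 tert-butyldimethylsilyl ether of 2; 4 acetonitrile
Product: 7 hydroxy lactone (4R,5S)-4-(hydroxymethyl)-5-methyl-5-(4-methylpent-3-en-1-yl)oxolan-2-one, via hydroxy nitrile 5 (not isolated), via silyloxy lactone 6 (not isolated)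
Conditions: MeCN, n-BuLi, THF, −78 °C → rt; then KOH, EtOH/H2O, 80 °C; then 2 M HCl, rt
Reagents that add atoms: acetonitrile (4), CC#N; potassium hydroxide (aqueous, supplies the carbonyl oxygen), [K+].[OH-]
Why: Epoxide opening by a nitrile-stabilised carbanion is an SN2 reaction at the less substituted oxirane carbon, which inverts the future C1 and leaves C11 untouched, and alkaline nitrile hydrolysis followed by acidification should close the γ-lactone on the tertiary C11 hydroxyl (gem-dialkyl effect, C2–O still silylated) before the acid cleaves the primary silyl ether.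

**Step 4**
Reactants: 7 hydroxy lactone
Product: 8 iodide (4S,5S)-4-(iodomethyl)-5-methyl-5-(4-methylpent-3-en-1-yl)oxolan-2-one
Conditions: PPh3, I2, imidazole, CH2Cl2, 0 °C → rt
Reagents that add atoms: iodine, II
Why: Appel-type iodination converts the primary alcohol into the iodide under neutral conditions that neither open nor translactonise the lactone, and no stereocentre is touched.

**Step 5**
Reactants: 8 iodide; 9 methyl acetoacetate
Product: 10 β-keto ester methyl 5-[(2S,3S)-2-methyl-2-(4-methylpent-3-en-1-yl)-5-oxooxolan-3-yl]-3-oxopentanoate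
Conditions: 9, NaH then n-BuLi, THF, 0 °C; then 8, −20 → 0 °C
Reagents that add atoms: methyl acetoacetate (9), COC(=O)CC(C)=O
Why: Weiler dianion alkylation: the γ-carbon of the acetoacetate dianion is a soft and very nucleophilic centre that should displace the primary iodide by SN2 faster than it deprotonates the lactone at low temperature, which adds C3 to C6.

**Step 6**
Reactants: 10 β-keto ester
Product: 11 (Z)-enol phosphate methyl (Z)-3-(diethoxyphosphoryloxy)-5-[(2S,3S)-2-methyl-2-(4-methylpent-3-en-1-yl)-5-oxooxolan-3-yl]pent-2-enoate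
Conditions: NaH, ClP(O)(OEt)2, Et2O, 0 °C
Reagents that add atoms: diethyl chlorophosphate, CCOP(=O)(Cl)OCC
Why: O-phosphorylation of the sodium chelate of a β-keto ester gives the (Z)-enol phosphate, and one equivalent of NaH removes only the far more acidic β-keto ester proton.

**Step 7**
Reactants: 11 (Z)-enol phosphate
Product: 12 (E)-β-methyl enoate methyl (E)-3-methyl-5-[(2S,3S)-2-methyl-2-(4-methylpent-3-en-1-yl)-5-oxooxolan-3-yl]pent-2-enoate
Conditions: Me2CuLi (from MeLi, CuI), Et2O, −78 → −45 °C
Reagents that add atoms: lithium dimethylcuprate, [Li+].C[Cu-]C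
Why: Addition–elimination of a Gilman cuprate on a β-phosphoryloxy enoate proceeds with retention of alkene geometry and installs the C4 methyl, while the lactone is inert to the cuprate at this temperature.

**Step 8**
Reactants: 12 (E)-β-methyl enoate
Product: 13 bicyclic lactone ester methyl 2-[(3S,3aS,6R,6aS)-3,6-dimethyl-3-(4-methylpent-3-en-1-yl)-1-oxohexahydro-1H-cyclopenta[c]furan-6-yl]acetate
Conditions: KN(SiMe3)2, 18-crown-6, THF, −78 → −20 °C; AcOH quench
Reagents that add atoms: none
Why: Intramolecular Michael addition (5-exo-trig): the potassium lactone enolate at C10 adds to C4 on the lactone face that carries the C2 tether, which enforces the cis lactone–cyclopentane fusion at C10, and the crown-ether-separated, non-chelated transition state should keep the ester-bearing C5 on the convex face, so that the C4 methyl ends cis to C9 (this should also be the more stable epimer).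

**Step 9**
Reactants: 13 bicyclic lactone ester
Product: 14 Weinreb amide 2-[(3S,3aS,6R,6aS)-3,6-dimethyl-3-(4-methylpent-3-en-1-yl)-1-oxohexahydro-1H-cyclopenta[c]furan-6-yl]-N-methoxy-N-methylacetamide
Conditions: MeNHOMe·HCl, i-PrMgCl, THF, −20 → 0 °C; dilute HCl work-up
Reagents that add atoms: N,O-dimethylhydroxylamine hydrochloride, CNOC.Cl
Why: Magnesium amide aminolysis of an ester (Weinreb amide formation) should take the methyl ester in preference to the lactone, whose carbonyl sits between a tertiary carbon and a tertiary alkoxy group, and any opened lactone recloses on the acidic work-up.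

**Step 10**
Reactants: 14 Weinreb amide
Product: 15 aldehyde 2-[(3S,3aS,6R,6aS)-3,6-dimethyl-1-oxo-3-(3-oxopropyl)hexahydro-1H-cyclopenta[c]furan-6-yl]-N-methoxy-N-methylacetamide
Conditions: O3, CH2Cl2/MeOH, −78 °C; then PPh3
Reagents that add atoms: ozone, [O-][O+]=O
Why: Ozonolysis with reductive work-up cleaves the only alkene present, the trisubstituted side-chain double bond, to the C14 aldehyde.

**Step 11**
Reactants: 15 aldehyde; 16 isopropenylmagnesium bromide
Product: 17 hydroxy enone (3S,3aS,6R,6aS)-3-(3-hydroxy-4-methylpent-4-en-1-yl)-3,6-dimethyl-6-(3-methyl-2-oxobut-3-en-1-yl)hexahydro-1H-cyclopenta[c]furan-1-one (C14 epimers)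
Conditions: CH2=C(CH3)MgBr (3.5 equiv), THF, −78 → 0 °C; inverse quench into cold 1 M HCl
Reagents that add atoms: isopropenylmagnesium bromide (16), C=C(C)[Mg]Br
Why: Grignard addition: the alkenyl Grignard adds to the aldehyde and, through the stable chelated adduct of the Weinreb amide, delivers the C6 ketone after a single addition, while the hindered lactone should survive at 0 °C and the C14 carbinol forms as an inconsequential epimer mixture.

**Step 12**
Reactants: 17 hydroxy enone
Product: 18 bis-enone (3S,3aS,6R,6aS)-3,6-dimethyl-6-(3-methyl-2-oxobut-3-en-1-yl)-3-(4-methyl-3-oxopent-4-en-1-yl)hexahydro-1H-cyclopenta[c]furan-1-one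
Conditions: Dess–Martin periodinane, NaHCO3, CH2Cl2, 0 °C → rt
Reagents that add atoms: none
Why: Dess–Martin oxidation of the secondary allylic alcohol gives the second isopropenyl ketone and erases the stereo-random C14 centre.

**Step 13**
Reactants: 18 bis-enone
Product: 19 diol (3S,3aS,6R,6aS)-6-[(2S)-2-hydroxy-3-methylbut-3-en-1-yl]-3-[(3S)-3-hydroxy-4-methylpent-4-en-1-yl]-3,6-dimethylhexahydro-1H-cyclopenta[c]furan-1-one
Conditions: (R)-Me-CBS oxazaborolidine [(R)-1-methyl-3,3-diphenyltetrahydro-1H,3H-pyrrolo[1,2-c][1,3,2]oxazaborole] (0.4 equiv), catecholborane, toluene, −78 °C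
Reagents that add atoms: none
Why: Corey–Bakshi–Shibata reduction: at both ketones the isopropenyl group acts as the large and the methylene as the small substituent, so the (R)-oxazaborolidine should deliver hydride to the same local face twice and set C6 and C14 as (S) under reagent control, and catecholborane at −78 °C does not hydroborate the alkenes or reduce the lactone.

**Step 14**
Reactants: 19 diol
Product: 20 bis(tert-butyldimethylsilyl) ether of 19
Conditions: t-BuMe2SiOTf, 2,6-lutidine, CH2Cl2, −78 → 0 °C
Reagents that add atoms: tert-butyldimethylsilyl triflate, CC(C)(C)[Si](C)(C)OS(=O)(=O)C(F)(F)F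
Why: Silyl triflate silylation protects both secondary allylic alcohols as ethers that survive hydride reduction, Swern conditions and the Lewis acid of the key step.

**Step 15**
Reactants: 20 bis(tert-butyldimethylsilyl) ether
Product: 21 diol (2S,5S)-5-(tert-butyldimethylsilyloxy)-2-{(1S,2S,3R)-3-[(2S)-2-(tert-butyldimethylsilyloxy)-3-methylbut-3-en-1-yl]-2-(hydroxymethyl)-3-methylcyclopentyl}-6-methylhept-6-en-2-ol
Conditions: LiAlH4, THF, 0 °C → rt
Reagents that add atoms: none
Why: LiAlH4 reduction of the lactone gives the primary C9 alcohol and frees the tertiary C11 alcohol, while silyl ethers and isolated alkenes are inert.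

**Step 16**
Reactants: 21 diol
Product: 22 bis(triethylsilyl) ether of 21 (C9–OSiEt3 and C11–OSiEt3)
Conditions: Et3SiOTf, 2,6-lutidine, CH2Cl2, −78 → 0 °C
Reagents that add atoms: triethylsilyl triflate, CC[Si](CC)(CC)OS(=O)(=O)C(F)(F)F
Why: A silyl triflate with 2,6-lutidine silylates both the primary and the hindered tertiary hydroxyl.

**Step 17**
Reactants: 22 bis(triethylsilyl) ether
Product: 23 key-step precursor aldehyde (C9 aldehyde on C10; C11 triethylsilyl ether; C6 and C14 tert-butyldimethylsilyl ethers)
Conditions: (COCl)2, DMSO, CH2Cl2, −78 → −40 °C; then Et3N, −78 → −20 °C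
Reagents that add atoms: none
Why: Swern oxidation of a primary triethylsilyl ether: the activated sulfoxide cleaves the primary Si–O bond selectively and oxidises C9 to the aldehyde, tertiary triethylsilyl and secondary tert-butyldimethylsilyl ethers stay intact, and the cold amine quench should not epimerise the hindered C10 centre.

**Step 18**
Reactants: 23 key-step precursor aldehyde
Product: 24 silylated hydroazulene with C7 exocyclic methylene and C9 hydroxyl (C9 unassigned)
Conditions: Me2AlCl (2.5 equiv), CH2Cl2 (0.005 M), −78 → −40 °C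
Reagents that add atoms: none
Why: Me2AlCl binds the C9 aldehyde oxygen, the terminal alkene carbon C8 of the isopropenyl group attacks the activated carbonyl, and a hydrogen of the C7 methyl passes to oxygen through a six-membered array, so that C8–C9 forms and the double bond moves to the exocyclic C7=CH2 position. The closest known reaction is the Lewis-acid-promoted type 2 intramolecular carbonyl-ene cyclisation of ω-isopropenyl aldehydes to 3-methylenecycloalkanols, which is established for six- and seven-membered rings. The seven-membered ring closes in the 7-endo mode with respect to the C7=C8 alkene (exo with respect to the carbonyl), and the trans arrangement of the C10 and C4 arms set in step 8 becomes the trans ring fusion. The only new stereocentre, C9, should follow the preference of the aluminium-bound oxygen for a pseudo-equatorial position in the bicyclic transition state, but it needs no control because step 20 removes it. The step needs hydrogen transfer from the methyl and not from C6–H, and C10 must keep its configuration: C6–H lies inside the forming ring and cannot reach the carbonyl oxygen, which rules out the silyl enol ether, and the non-basic, proton-scavenging Lewis acid at low temperature leaves the α-centre alone. The silyl ether on O11 prevents lactol formation, and the side-chain isopropenyl group could only close a nine-membered ring, so it should remain a spectator at high dilution.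

**Step 19**
Reactants: 24 silylated hydroazulene C9 alcohol
Product: 25 C9 O-(imidazol-1-ylthiocarbonyl) derivative of 24
Conditions: 1,1'-thiocarbonyldiimidazole, 4-(dimethylamino)pyridine (cat.), toluene, 90 °C
Reagents that add atoms: 1,1'-thiocarbonyldiimidazole, S=C(n1ccnc1)n1ccnc1
Why: Thioacylation of the secondary C9 alcohol under neutral conditions (first half of the Barton–McCombie deoxygenation) avoids an alkoxide that could induce silyl migration from O11.

**Step 20**
Reactants: 25 C9 thiocarbamate
Product: 26 tris-silylated hydroazulene lacking the C9 oxygen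
Conditions: Bu3SnH (3 equiv, 0.2 M), azobisisobutyronitrile, toluene, 100 °C
Reagents that add atoms: none
Why: Barton–McCombie radical deoxygenation: stannyl radical addition to the thiocarbonyl, fragmentation to the secondary C9 radical and fast hydrogen transfer from concentrated Bu3SnH remove the C9 oxygen before the homoallylic radical can rearrange.

**Step 21**
Reactants: 26 tris-silyl ether
Product: 27 triol (free hydroxyls at C6, C11, C14)
Conditions: Bu4NF, THF, rt → 50 °C
Reagents that add atoms: none
Why: Fluoride-mediated desilylation cleaves the two secondary tert-butyldimethylsilyl ethers and the tertiary triethylsilyl ether without touching any stereocentre.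

**Step 22**
Reactants: 27 triol
Product: 28 target diacetate CNP0151143.1
Conditions: Ac2O, pyridine, 4-(dimethylamino)pyridine (cat.), CH2Cl2, 0 °C → rt
Reagents that add atoms: acetic anhydride, CC(=O)OC(C)=O
Why: Acetylation esterifies the two secondary allylic alcohols, whereas the hindered tertiary C11 alcohol should not react under these mild conditions.

**Compound list**

1 | geraniol, (E)-3,7-dimethylocta-2,6-dien-1-ol | CC(C)=CCC/C(C)=C/CO | starting material
2 | (2S,3S)-2,3-epoxygeraniol, [(2S,3S)-3-methyl-3-(4-methylpent-3-en-1-yl)oxiran-2-yl]methanol | OC[C@@H]1O[C@@]1(C)CCC=C(C)C | intermediate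
3 | tert-butyldimethylsilyl ether of 2 | CC(C)(C)[Si](C)(C)OC[C@@H]1O[C@@]1(C)CCC=C(C)C | intermediate
4 | acetonitrile | CC#N | starting material
5 | (3R,4S)-3-[(tert-butyldimethylsilyloxy)methyl]-4-hydroxy-4,8-dimethylnon-7-enenitrile | CC(C)(C)[Si](C)(C)OC[C@H]([C@@](C)(O)CCC=C(C)C)CC#N | intermediate (not isolated)
6 | (4R,5S)-4-[(tert-butyldimethylsilyloxy)methyl]-5-methyl-5-(4-methylpent-3-en-1-yl)oxolan-2-one | CC(C)(C)[Si](C)(C)OC[C@H]1CC(=O)O[C@@]1(C)CCC=C(C)C | intermediate (not isolated)
7 | (4R,5S)-4-(hydroxymethyl)-5-methyl-5-(4-methylpent-3-en-1-yl)oxolan-2-one | OC[C@H]1CC(=O)O[C@@]1(C)CCC=C(C)C | intermediate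
8 | (4S,5S)-4-(iodomethyl)-5-methyl-5-(4-methylpent-3-en-1-yl)oxolan-2-one | IC[C@H]1CC(=O)O[C@@]1(C)CCC=C(C)C | intermediate
9 | methyl acetoacetate | COC(=O)CC(C)=O | starting material
10 | methyl 5-[(2S,3S)-2-methyl-2-(4-methylpent-3-en-1-yl)-5-oxooxolan-3-yl]-3-oxopentanoate | COC(=O)CC(=O)CC[C@H]1CC(=O)O[C@@]1(C)CCC=C(C)C | intermediate
11 | methyl (Z)-3-(diethoxyphosphoryloxy)-5-[(2S,3S)-2-methyl-2-(4-methylpent-3-en-1-yl)-5-oxooxolan-3-yl]pent-2-enoate | COC(=O)/C=C(\OP(=O)(OCC)OCC)CC[C@H]1CC(=O)O[C@@]1(C)CCC=C(C)C | intermediate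
12 | methyl (E)-3-methyl-5-[(2S,3S)-2-methyl-2-(4-methylpent-3-en-1-yl)-5-oxooxolan-3-yl]pent-2-enoate | COC(=O)/C=C(\C)CC[C@H]1CC(=O)O[C@@]1(C)CCC=C(C)C | intermediate
13 | methyl 2-[(3S,3aS,6R,6aS)-3,6-dimethyl-3-(4-methylpent-3-en-1-yl)-1-oxohexahydro-1H-cyclopenta[c]furan-6-yl]acetate (cis-fused; C4 methyl cis to C9) | COC(=O)C[C@@]1(C)CC[C@H]2[C@@H]1C(=O)O[C@@]2(C)CCC=C(C)C | intermediate
14 | 2-[(3S,3aS,6R,6aS)-3,6-dimethyl-3-(4-methylpent-3-en-1-yl)-1-oxohexahydro-1H-cyclopenta[c]furan-6-yl]-N-methoxy-N-methylacetamide | CON(C)C(=O)C[C@@]1(C)CC[C@H]2[C@@H]1C(=O)O[C@@]2(C)CCC=C(C)C | intermediate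
15 | 2-[(3S,3aS,6R,6aS)-3,6-dimethyl-1-oxo-3-(3-oxopropyl)hexahydro-1H-cyclopenta[c]furan-6-yl]-N-methoxy-N-methylacetamide | CON(C)C(=O)C[C@@]1(C)CC[C@H]2[C@@H]1C(=O)O[C@@]2(C)CCC=O | intermediate
16 | isopropenylmagnesium bromide (commercial THF solution) | C=C(C)[Mg]Br | starting material
17 | (3S,3aS,6R,6aS)-3-(3-hydroxy-4-methylpent-4-en-1-yl)-3,6-dimethyl-6-(3-methyl-2-oxobut-3-en-1-yl)hexahydro-1H-cyclopenta[c]furan-1-one, C14 epimers | C=C(C)C(=O)C[C@@]1(C)CC[C@H]2[C@@H]1C(=O)O[C@@]2(C)CCC(O)C(C)=C | intermediate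
18 | (3S,3aS,6R,6aS)-3,6-dimethyl-6-(3-methyl-2-oxobut-3-en-1-yl)-3-(4-methyl-3-oxopent-4-en-1-yl)hexahydro-1H-cyclopenta[c]furan-1-one | C=C(C)C(=O)C[C@@]1(C)CC[C@H]2[C@@H]1C(=O)O[C@@]2(C)CCC(=O)C(C)=C | intermediate
19 | (3S,3aS,6R,6aS)-6-[(2S)-2-hydroxy-3-methylbut-3-en-1-yl]-3-[(3S)-3-hydroxy-4-methylpent-4-en-1-yl]-3,6-dimethylhexahydro-1H-cyclopenta[c]furan-1-one | C=C(C)[C@@H](O)C[C@@]1(C)CC[C@H]2[C@@H]1C(=O)O[C@@]2(C)CC[C@H](O)C(C)=C | intermediate
20 | bis(tert-butyldimethylsilyl) ether of 19 (O6 and O14) | C=C(C)[C@@H](O[Si](C)(C)C(C)(C)C)C[C@@]1(C)CC[C@H]2[C@@H]1C(=O)O[C@@]2(C)CC[C@H](O[Si](C)(C)C(C)(C)C)C(C)=C | intermediate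
21 | (2S,5S)-5-(tert-butyldimethylsilyloxy)-2-{(1S,2S,3R)-3-[(2S)-2-(tert-butyldimethylsilyloxy)-3-methylbut-3-en-1-yl]-2-(hydroxymethyl)-3-methylcyclopentyl}-6-methylhept-6-en-2-ol | C=C(C)[C@H](CC[C@](C)(O)[C@H]1CC[C@](C)(C[C@H](O[Si](C)(C)C(C)(C)C)C(C)=C)[C@H]1CO)O[Si](C)(C)C(C)(C)C | intermediate
22 | bis(triethylsilyl) ether of 21 (O9 and O11) | C=C(C)[C@H](CC[C@](C)(O[Si](CC)(CC)CC)[C@H]1CC[C@](C)(C[C@H](O[Si](C)(C)C(C)(C)C)C(C)=C)[C@H]1CO[Si](CC)(CC)CC)O[Si](C)(C)C(C)(C)C | intermediate
23 | key-step precursor: cyclopentane with the C9 aldehyde on C10, the C4 arm CH2–CH(OSiMe2tBu)–C(CH3)=CH2 and the C1 side chain with O11–SiEt3 and O14–SiMe2tBu; configurations as in 21 | C=C(C)[C@H](CC[C@](C)(O[Si](CC)(CC)CC)[C@H]1CC[C@](C)(C[C@H](O[Si](C)(C)C(C)(C)C)C(C)=C)[C@H]1C=O)O[Si](C)(C)C(C)(C)C | intermediate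
24 | trans-fused hydroazulene with C7 exocyclic methylene, C9 hydroxyl (unassigned), O6 and O14 as tert-butyldimethylsilyl ethers, O11 as triethylsilyl ether | C=C(C)[C@H](CC[C@](C)(O[Si](CC)(CC)CC)[C@H]1CC[C@]2(C)C[C@H](O[Si](C)(C)C(C)(C)C)C(=C)CC(O)[C@@H]12)O[Si](C)(C)C(C)(C)C | intermediate
25 | C9 O-(imidazol-1-ylthiocarbonyl) derivative of 24 | C=C(C)[C@H](CC[C@](C)(O[Si](CC)(CC)CC)[C@H]1CC[C@]2(C)C[C@H](O[Si](C)(C)C(C)(C)C)C(=C)CC(OC(=S)n3ccnc3)[C@@H]12)O[Si](C)(C)C(C)(C)C | intermediate
26 | tris-silylated hydroazulene without C9 oxygen (O6 and O14 tert-butyldimethylsilyl, O11 triethylsilyl) | C=C(C)[C@H](CC[C@](C)(O[Si](CC)(CC)CC)[C@H]1CC[C@]2(C)C[C@H](O[Si](C)(C)C(C)(C)C)C(=C)CC[C@@H]12)O[Si](C)(C)C(C)(C)C | intermediate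
27 | triol (1S,4R,6S,10S,11S,14S), free hydroxyls at C6, C11 and C14 | C=C(C)[C@H](CC[C@](C)(O)[C@H]1CC[C@]2(C)C[C@H](O)C(=C)CC[C@@H]12)O | intermediate
28 | CNP0151143.1, 6,14-diacetate of 27 | C=C(C)[C@H](CC[C@](C)(O)[C@H]1CC[C@]2(C)C[C@H](OC(C)=O)C(=C)CC[C@@H]12)OC(C)=O | target

**Step count and risk**

Total steps: 22. Longest linear sequence: 22 steps (geraniol to target).

Steps most likely to fail:

1. Step 18. The ring may not close at the hindered aldehyde, a stepwise cationic course may leave an endocyclic alkene, or the Lewis acid may strip silyl ethers. Fallback: replace the ene donor by an allylsilane and close the same bond by an intramolecular Hosomi–Sakurai allylation; it sets out from 15 and comes back at 24. One equivalent of 16 at −78 °C would add to the aldehyde of 15 only and give the C14 allylic alcohol F1. The Grignard reagent [3-(trimethylsilyl)prop-1-en-2-yl]magnesium bromide F2, prepared from (2-bromoallyl)trimethylsilane and Mg, would then convert the Weinreb amide into the silylmethyl enone F3. Dess–Martin oxidation would give the bis-enone F4, twofold reduction as in step 13 the diol F5, and silylation with t-BuMe2SiCl and imidazole the bis-silyl ether F6. LiAlH4 reduction would give the diol F7, Et3SiOTf the bis(triethylsilyl) ether F8, and Swern oxidation as in step 17 the allylsilane aldehyde F9. BF3·OEt2 in CH2Cl2 at −78 °C should then make the allylsilane terminus C8 attack C9 with loss of the silyl group, which forms the same bond and the same exocyclic methylene and gives 24.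

2. Step 8. Facial selectivity at C4 may be poor if a metal-chelated transition state places C5 on the concave face. Fallback: replace the enolate by its silyl ketene acetal; it sets out from 12 and comes back at 13. LiN(iPr)2 in the presence of Me3SiCl (THF, −78 °C) would convert 12 into the silyl ketene acetal F10. TiCl4 in CH2Cl2 at −78 °C would then effect an intramolecular Mukaiyama–Michael addition through an open transition state in which the titanium-bound ester is forced to the convex side, and aqueous work-up gives 13.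

3. Step 3. SN2 attack of the hard lithium carbanion at the hindered oxirane carbon may be sluggish, with self-condensation of the nitrile anion taking over. Fallback: an alkoxide-assisted organocopper opening of the unprotected epoxy alcohol followed by oxidative lactonisation; it sets out from 2 and comes back at 6 and then 7. CH2=CHMgBr with CuI (THF/Et2O, −20 °C) should open 2 at the carbon next to the carbinol with the same inversion and give the 1,3-diol F11. t-BuMe2SiCl and imidazole would silylate the primary hydroxyl to F12. 9-Borabicyclo[3.3.1]nonane followed by H2O2/NaOH would hydroborate only the vinyl group and give the diol F13. 2,2,6,6-Tetramethylpiperidin-1-oxyl (cat.) with PhI(OAc)2 would oxidise the primary alcohol and close the lactone 6, and 2 M HCl would remove the silyl ether to give 7.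

**Further compounds**

F1 | step 18 | 2-[(3S,3aS,6R,6aS)-3-(3-hydroxy-4-methylpent-4-en-1-yl)-3,6-dimethyl-1-oxohexahydro-1H-cyclopenta[c]furan-6-yl]-N-methoxy-N-methylacetamide, C14 epimers | CON(C)C(=O)C[C@@]1(C)CC[C@H]2[C@@H]1C(=O)O[C@@]2(C)CCC(O)C(C)=C
F2 | step 18 | [3-(trimethylsilyl)prop-1-en-2-yl]magnesium bromide | C=C(C[Si](C)(C)C)[Mg]Br
F3 | step 18 | (3S,3aS,6R,6aS)-3-(3-hydroxy-4-methylpent-4-en-1-yl)-3,6-dimethyl-6-{2-oxo-3-[(trimethylsilyl)methyl]but-3-en-1-yl}hexahydro-1H-cyclopenta[c]furan-1-one, C14 epimers | C=C(C[Si](C)(C)C)C(=O)C[C@@]1(C)CC[C@H]2[C@@H]1C(=O)O[C@@]2(C)CCC(O)C(C)=C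
F4 | step 18 | bis-enone analogue of 18 with CH2SiMe3 in place of the C7 methyl | C=C(C[Si](C)(C)C)C(=O)C[C@@]1(C)CC[C@H]2[C@@H]1C(=O)O[C@@]2(C)CCC(=O)C(C)=C
F5 | step 18 | (6S,14S)-diol analogue of 19 with CH2SiMe3 in place of the C7 methyl | C=C(C[Si](C)(C)C)[C@@H](O)C[C@@]1(C)CC[C@H]2[C@@H]1C(=O)O[C@@]2(C)CC[C@H](O)C(C)=C
F6 | step 18 | bis(tert-butyldimethylsilyl) ether of F5 | C=C(C[Si](C)(C)C)[C@@H](O[Si](C)(C)C(C)(C)C)C[C@@]1(C)CC[C@H]2[C@@H]1C(=O)O[C@@]2(C)CC[C@H](O[Si](C)(C)C(C)(C)C)C(C)=C
F7 | step 18 | C9,C11-diol analogue of 21 with CH2SiMe3 in place of the C7 methyl | C=C(C)[C@H](CC[C@](C)(O)[C@H]1CC[C@](C)(C[C@H](O[Si](C)(C)C(C)(C)C)C(=C)C[Si](C)(C)C)[C@H]1CO)O[Si](C)(C)C(C)(C)C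
F8 | step 18 | bis(triethylsilyl) ether of F7 | C=C(C)[C@H](CC[C@](C)(O[Si](CC)(CC)CC)[C@H]1CC[C@](C)(C[C@H](O[Si](C)(C)C(C)(C)C)C(=C)C[Si](C)(C)C)[C@H]1CO[Si](CC)(CC)CC)O[Si](C)(C)C(C)(C)C
F9 | step 18 | allylsilane aldehyde, analogue of 23 with CH2SiMe3 in place of the C7 methyl | C=C(C)[C@H](CC[C@](C)(O[Si](CC)(CC)CC)[C@H]1CC[C@](C)(C[C@H](O[Si](C)(C)C(C)(C)C)C(=C)C[Si](C)(C)C)[C@H]1C=O)O[Si](C)(C)C(C)(C)C
F10 | step 8 | trimethylsilyl ketene acetal of lactone 12 | COC(=O)/C=C(\C)CC[C@H]1C=C(O[Si](C)(C)C)O[C@@]1(C)CCC=C(C)C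
F11 | step 3 | (2R,3S)-2-ethenyl-3,7-dimethyloct-6-ene-1,3-diol | OC[C@H]([C@@](C)(O)CCC=C(C)C)C=C
F12 | step 3 | 1-O-tert-butyldimethylsilyl ether of F11 | CC(C)(C)[Si](C)(C)OC[C@H]([C@@](C)(O)CCC=C(C)C)C=C
F13 | step 3 | (3R,4S)-3-[(tert-butyldimethylsilyloxy)methyl]-4,8-dimethylnon-7-ene-1,4-diol | CC(C)(C)[Si](C)(C)OC[C@H]([C@@](C)(O)CCC=C(C)C)CCO
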